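**Plan**

- Cuts: (a) the O1–C2 and C3–C4 bonds of ring C of the top unit, in one retro-[4+2] step, giving an o-quinone methide and a (Z)-styrenyl MIDA boronate that supplies C2, C3 and ring B; (b) the carbinol bond from C4 of the top unit to C6 of the middle unit; (c) the lower interflavan bond from C4 of the middle unit to C6 of the bottom unit.
- Forward order: (−)-epicatechin is benzylated and brominated at C8; a C4-activated copy is coupled to C6 of a second copy to give the middle–bottom dimer; C6 of the middle unit is iodinated, metalated and added to a ring A salicylaldehyde; the benzhydrol is ionised and ring C of the top unit is closed by cycloaddition; C–B is oxidised to C–OH; hydrogenolysis removes all benzyl groups and both bromines.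
- Stereochemistry: the centres at C2 and C3 of the two lower units come from (−)-epicatechin; C4 of the middle unit from attack anti to the 3-OH on the flavan-4-yl cation; C2/C3 of the top unit cis from suprafacial addition to the (Z)-alkene; C4 of the top unit trans to C3 from the exo approach; absolute sense from the chiral phosphoric acid; C3–O from stereoretentive oxidation.
- Enabling feature: in the top unit the phenolic oxygen O1 on C8a of the phloroglucinol ring A sits ortho to C4a, which bears the doubly benzylic C4. Ionisation at C4 therefore gives the 1-oxadiene O1=C8a–C4a=C4. C2 is benzylic to the catechol ring B and β to boron, so the alkene is polarised to bond C3 to C4 and C2 to O1.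

Key step: step 10

Remark: the target is read as epicatechin-(4β→6)-epicatechin-(4β→6)-epicatechin, every unit 2R,3R and both interflavan bonds trans to the adjacent 3-OH.
Remark: the sense of induction of the phosphoric acid cannot be fixed on paper for this substrate; the (R)-acid is written, and its enantiomer is the direct substitute should it select the other face.

**Route**

Step 1
Reactants: 1 (−)-epicatechin
Product: 2 5,7,3',4'-tetra-O-benzyl-(−)-epicatechin
Conditions: BnBr (4.4 equiv), K2CO3, DMF, 0 °C → rt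
Reagents that add atoms: benzyl bromide, BrCc1ccccc1
Why: Williamson etherification of the four phenols under carbonate base should leave the secondary 3-OH and both stereocentres untouched.

Step 2
Reactants: 2 5,7,3',4'-tetra-O-benzyl-(−)-epicatechin
Product: 3 8-bromo-5,7,3',4'-tetra-O-benzyl-(−)-epicatechin
Conditions: NBS (1.0 equiv), CH2Cl2, −78 °C → rt
Reagents that add atoms: N-bromosuccinimide, O=C1CCC(=O)N1Br
Why: electrophilic aromatic bromination should take the more accessible phloroglucinol position C8 (flanked by O1 and one benzyloxy group) ahead of C6 (flanked by two benzyloxy groups), as is usual for benzylated flavan-3-ols.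

Step 3
Reactants: 3 8-bromo-5,7,3',4'-tetra-O-benzyl-(−)-epicatechin
Product: 4 8-bromo-5,7,3',4'-tetra-O-benzyl-4β-(2-hydroxyethoxy)-(−)-epicatechin (4-alkoxy group trans to the 3-OH)
Conditions: DDQ (2 equiv), HOCH2CH2OH, DMAP, CH2Cl2, rt
Reagents that add atoms: ethylene glycol, OCCO
Why: DDQ benzylic oxidation (hydride abstraction from C4 gives a cation stabilised by the ring A oxygens) with capture by ethylene glycol on the face anti to the 3-OH should set the 4β-alkoxy group.

Step 4
Reactants: 3 8-bromo-5,7,3',4'-tetra-O-benzyl-(−)-epicatechin (4 equiv); 4 8-bromo-5,7,3',4'-tetra-O-benzyl-4β-(2-hydroxyethoxy)-(−)-epicatechin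
Product: 5 protected dimer diol, [8-bromo-5,7,3',4'-tetra-O-benzyl-epicatechin]-(4β→6)-[8-bromo-5,7,3',4'-tetra-O-benzyl-epicatechin], 3-OH free in both units
Conditions: TMSOTf (0.2 equiv), CH2Cl2, −78 °C; Et3N quench
Reagents that add atoms: none
Why: Lewis-acid-promoted Friedel–Crafts coupling of a flavan-4-yl cation, in which bromine blocks C8 of 3 so that C6 attacks the C4 cation of 4 anti to its 3-OH (4β, 3,4-trans), while the excess of 3 suppresses self-condensation of 4.

Step 5
Reactants: 5 protected dimer diol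
Product: 6 deca-O-benzyl dimer (3-O-benzyl ether of both units of 5)
Conditions: NaH, BnBr, nBu4NI (cat.), DMF, 0 °C → rt
Reagents that add atoms: benzyl bromide, BrCc1ccccc1
Why: Williamson etherification of the two secondary alkoxides should mask the hydroxyl groups against the Grignard reagent of step 8 and the cationic key step without touching a stereocentre.

Step 6
Reactants: 6 deca-O-benzyl dimer
Product: 7 6-iodo derivative of 6 (iodine at C6 of the upper, 4-linked unit)
Conditions: NIS (1.1 equiv), CH2Cl2/MeCN, 0 °C → rt, dark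
Reagents that add atoms: N-iodosuccinimide, O=C1CCC(=O)N1I
Why: electrophilic aromatic iodination should occur at the only unsubstituted phloroglucinol-type carbon left in the molecule, the catechol ether and benzyl rings being far less nucleophilic.

Step 7
Reactants: 8 3,5-bis(benzyloxy)phenol
Product: 9 2,4-bis(benzyloxy)-6-hydroxybenzaldehyde
Conditions: MgCl2, Et3N, (CH2O)n, MeCN, reflux; then 1 M HCl
Reagents that add atoms: paraformaldehyde, written as formaldehyde, C=O
Why: magnesium-mediated ortho-formylation of a phenol (Casnati–Skattebøl reaction), in which the magnesium phenoxide directs formaldehyde to the ortho carbon and a second equivalent oxidises the benzylic alkoxide to the aldehyde.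

Step 8
Reactants: 7 6-iodo deca-O-benzyl dimer; 9 2,4-bis(benzyloxy)-6-hydroxybenzaldehyde
Product: 12 ortho-hydroxybenzhydrol of the protected dimer (both carbinol epimers), via aryl-magnesium chloride 10 (not isolated), via chloromagnesium phenoxide 11 (not isolated)
Conditions: 7, iPrMgCl·LiCl (1.1 equiv), THF, −20 → 0 °C; separately 9 (1.5 equiv), iPrMgCl·LiCl (1.5 equiv), THF, −40 °C; combine, −40 °C → rt; aq NH4Cl; triethylamine-deactivated silica
Reagents that add atoms: none
Why: iodine–magnesium exchange should be selective for C–I over the two C–Br bonds, and addition of the aryl Grignard to the chelated magnesium phenoxide of a salicylaldehyde is the standard route to o-hydroxybenzhydrols; the carbinol centre forms unselectively and is destroyed in step 10.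

Step 9
Reactants: 13 (Z)-(2-bromovinyl)boronic acid MIDA ester; 14 3,4-bis(benzyloxy)phenylboronic acid
Product: 15 (Z)-[2-(3,4-bis(benzyloxy)phenyl)vinyl]boronic acid MIDA ester
Conditions: Pd(OAc)2 (5 mol %), SPhos (2-dicyclohexylphosphino-2',6'-dimethoxybiphenyl, 10 mol %), K3PO4, THF, 45 °C
Reagents that add atoms: none
Why: Suzuki–Miyaura coupling under anhydrous conditions, in which the tetracoordinate MIDA boronate stays inert and the geometry of the alkenyl bromide is retained.

Step 10
Reactants: 12 ortho-hydroxybenzhydrol of the protected dimer; 15 (Z)-[2-(3,4-bis(benzyloxy)phenyl)vinyl]boronic acid MIDA ester (2 equiv)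
Product: 17 protected trimer bearing B(MIDA) at C3 of the top unit (2α-aryl 3α-boryl 4β-aryl), via o-quinone methide 16 (not isolated)
Conditions: (R)-3,3'-bis(2,4,6-triisopropylphenyl)-1,1'-binaphthyl-2,2'-diyl hydrogen phosphate [(R)-TRIP, 10 mol %], 5 Å molecular sieves, CH2Cl2, −20 °C → rt
Reagents that add atoms: none
Why: Proposed new method: the chiral phosphoric acid dehydrates 12 to the hydrogen-bonded (E)-o-quinone methide 16 (O1=C8a–C4a=C4), which adds across the C=C bond of 15 in an inverse-electron-demand oxa-[4+2] cycloaddition, the methide carbon C4 bonding to the boron-bearing carbon (C3) ahead of O1 bonding to the benzylic carbon (C2). The closest known reaction types are the phosphoric-acid-catalysed [4+2] cycloaddition of o-hydroxybenzhydrol-derived o-quinone methides with styrenes and the use of alkenyl MIDA boronates as π-nucleophiles toward electrophiles (epoxidation, halogenation); an alkenyl boronate has not been shown as the 2π partner of an o-quinone methide. Ring C closes in the hetero-Diels–Alder mode (4π oxadiene plus 2π alkene, both bonds formed on one face of each partner; in the stepwise limit a six-membered closure of the phenoxide oxygen onto the benzylic cation). C2 and C3 are set cis by suprafacial addition to the (Z)-alkene; C4 is set trans to C3 by the exo transition state, which keeps B(MIDA) away from the twisted, di-ortho-substituted middle-unit aryl on C4; the absolute sense is set by the catalyst, which blocks one face of the bound o-quinone methide. The step needs regioselectivity (secured because positive charge at C2 is stabilised by the para-benzyloxy group of the 3,4-bis(benzyloxy)phenyl ring and by σ(C–B) hyperconjugation of the tetracoordinate boron), exo and face selectivity as argued, and retention of boron (secured because the MIDA cage offers no easy path for loss of a boron cation, unlike a trifluoroborate). Because the lower units are enantiopure, a wrong-face adduct would be a diastereomer that chromatography should remove.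

Step 11
Reactants: 17 protected trimer bearing B(MIDA) at C3 of the top unit
Product: 19 protected trimer with free 3-OH in the top unit, via boronic acid 18 (not isolated)
Conditions: 1 M NaOH aq (3 equiv), THF, rt, 15 min; then 30% H2O2, 0 °C → rt; aq Na2S2O3
Reagents that add atoms: hydrogen peroxide, OO
Why: aqueous base releases the boronic acid from MIDA, and peroxide oxidation proceeds by 1,2-migration of C3 from boron to oxygen with retention, which should give the 3α-OH cis to the 2-aryl group.

Step 12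
Reactants: 19 protected trimer with free 3-OH in the top unit
Product: 20 epicatechin-(4β→6)-epicatechin-(4β→6)-epicatechin (target)
Conditions: H2 (1 atm), Pd(OH)2/C, Et3N, THF/MeOH/H2O, rt
Reagents that add atoms: none
Why: catalytic hydrogenolysis should cleave all fourteen benzyl ethers and hydrodehalogenate both aryl bromides, with Et3N trapping HBr to protect the acid-labile interflavan bonds, and no stereocentre is touched.

**Compound list**

1 | (−)-epicatechin | Oc1cc(O)c2c(c1)O[C@H](c1ccc(O)c(O)c1)[C@H](O)C2 | starting material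
2 | 5,7,3',4'-tetra-O-benzyl-(−)-epicatechin | O(Cc4ccccc4)c1cc(OCc4ccccc4)c2c(c1)O[C@H](c1ccc(OCc4ccccc4)c(OCc4ccccc4)c1)[C@H](O)C2 | intermediate
3 | 8-bromo-5,7,3',4'-tetra-O-benzyl-(−)-epicatechin | O(Cc4ccccc4)c1cc(OCc4ccccc4)c2c(c1Br)O[C@H](c1ccc(OCc4ccccc4)c(OCc4ccccc4)c1)[C@H](O)C2 | intermediate
4 | 8-bromo-5,7,3',4'-tetra-O-benzyl-4β-(2-hydroxyethoxy)-(−)-epicatechin | O(Cc4ccccc4)c1cc(OCc4ccccc4)c2c(c1Br)O[C@H](c1ccc(OCc4ccccc4)c(OCc4ccccc4)c1)[C@H](O)[C@H]2OCCO | intermediate
5 | protected dimer diol, [8-bromo-tetra-O-benzyl-epicatechin]-(4β→6)-[8-bromo-tetra-O-benzyl-epicatechin] | c1c(OCc4ccccc4)c(Br)c2c(c1OCc4ccccc4)[C@H](c1c(OCc4ccccc4)c(Br)c3c(c1OCc4ccccc4)C[C@@H](O)[C@@H](c1ccc(OCc4ccccc4)c(OCc4ccccc4)c1)O3)[C@@H](O)[C@@H](c1ccc(OCc4ccccc4)c(OCc4ccccc4)c1)O2 | intermediate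
6 | deca-O-benzyl dimer (both 3-OH benzylated) | c1c(OCc4ccccc4)c(Br)c2c(c1OCc4ccccc4)[C@H](c1c(OCc4ccccc4)c(Br)c3c(c1OCc4ccccc4)C[C@@H](OCc4ccccc4)[C@@H](c1ccc(OCc4ccccc4)c(OCc4ccccc4)c1)O3)[C@@H](OCc4ccccc4)[C@@H](c1ccc(OCc4ccccc4)c(OCc4ccccc4)c1)O2 | intermediate
7 | 6-iodo deca-O-benzyl dimer (iodine at C6 of the upper unit) | Ic1c(OCc4ccccc4)c(Br)c2c(c1OCc4ccccc4)[C@H](c1c(OCc4ccccc4)c(Br)c3c(c1OCc4ccccc4)C[C@@H](OCc4ccccc4)[C@@H](c1ccc(OCc4ccccc4)c(OCc4ccccc4)c1)O3)[C@@H](OCc4ccccc4)[C@@H](c1ccc(OCc4ccccc4)c(OCc4ccccc4)c1)O2 | intermediate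
8 | 3,5-bis(benzyloxy)phenol | Oc1cc(OCc2ccccc2)cc(OCc2ccccc2)c1 | starting material
9 | 2,4-bis(benzyloxy)-6-hydroxybenzaldehyde | O=Cc1c(O)cc(OCc2ccccc2)cc1OCc2ccccc2 | intermediate
10 | aryl-magnesium chloride of the dimer (C6–MgCl in the upper unit), not isolated | Cl[Mg]c1c(OCc4ccccc4)c(Br)c2c(c1OCc4ccccc4)[C@H](c1c(OCc4ccccc4)c(Br)c3c(c1OCc4ccccc4)C[C@@H](OCc4ccccc4)[C@@H](c1ccc(OCc4ccccc4)c(OCc4ccccc4)c1)O3)[C@@H](OCc4ccccc4)[C@@H](c1ccc(OCc4ccccc4)c(OCc4ccccc4)c1)O2 | intermediate
11 | chloromagnesium phenoxide of 9, not isolated | O=Cc1c(O[Mg]Cl)cc(OCc2ccccc2)cc1OCc2ccccc2 | intermediate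
12 | ortho-hydroxybenzhydrol, [2,4-bis(benzyloxy)-6-hydroxyphenyl][C6 of the upper unit of 6]methanol, both carbinol epimers | OC(c5c(O)cc(OCc4ccccc4)cc5OCc4ccccc4)c1c(OCc4ccccc4)c(Br)c2c(c1OCc4ccccc4)[C@H](c1c(OCc4ccccc4)c(Br)c3c(c1OCc4ccccc4)C[C@@H](OCc4ccccc4)[C@@H](c1ccc(OCc4ccccc4)c(OCc4ccccc4)c1)O3)[C@@H](OCc4ccccc4)[C@@H](c1ccc(OCc4ccccc4)c(OCc4ccccc4)c1)O2 | intermediate
13 | (Z)-(2-bromovinyl)boronic acid MIDA ester | C[N+]12CC(=O)O[B-]1(/C=C\Br)OC(=O)C2 | starting material
14 | 3,4-bis(benzyloxy)phenylboronic acid | OB(O)c1ccc(OCc2ccccc2)c(OCc2ccccc2)c1 | starting material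
15 | (Z)-[2-(3,4-bis(benzyloxy)phenyl)vinyl]boronic acid MIDA ester | C[N+]12CC(=O)O[B-]1(/C=C\c3ccc(OCc4ccccc4)c(OCc4ccccc4)c3)OC(=O)C2 | intermediate
16 | (E)-o-quinone methide, 3,5-bis(benzyloxy)-6-(arylmethylidene)cyclohexa-2,4-dien-1-one with the dimer as aryl group, not isolated | O=C1C=C(OCc4ccccc4)C=C(OCc4ccccc4)/C1=C\c1c(OCc4ccccc4)c(Br)c2c(c1OCc4ccccc4)[C@H](c1c(OCc4ccccc4)c(Br)c3c(c1OCc4ccccc4)C[C@@H](OCc4ccccc4)[C@@H](c1ccc(OCc4ccccc4)c(OCc4ccccc4)c1)O3)[C@@H](OCc4ccccc4)[C@@H](c1ccc(OCc4ccccc4)c(OCc4ccccc4)c1)O2 | intermediate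
17 | protected trimer with B(MIDA) in place of the 3-OH of the top unit (2α-aryl, 3α-boryl, 4β-aryl) | O(Cc4ccccc4)c1cc(OCc4ccccc4)c2c(c1)O[C@H](c1ccc(OCc4ccccc4)c(OCc4ccccc4)c1)[C@H]([B-]56OC(=O)C[N+]5(C)CC(=O)O6)[C@H]2c1c(OCc4ccccc4)c(Br)c2c(c1OCc4ccccc4)[C@H](c1c(OCc4ccccc4)c(Br)c3c(c1OCc4ccccc4)C[C@@H](OCc4ccccc4)[C@@H](c1ccc(OCc4ccccc4)c(OCc4ccccc4)c1)O3)[C@@H](OCc4ccccc4)[C@@H](c1ccc(OCc4ccccc4)c(OCc4ccccc4)c1)O2 | intermediate
18 | boronic acid at C3 of the top unit, not isolated | O(Cc4ccccc4)c1cc(OCc4ccccc4)c2c(c1)O[C@H](c1ccc(OCc4ccccc4)c(OCc4ccccc4)c1)[C@H](B(O)O)[C@H]2c1c(OCc4ccccc4)c(Br)c2c(c1OCc4ccccc4)[C@H](c1c(OCc4ccccc4)c(Br)c3c(c1OCc4ccccc4)C[C@@H](OCc4ccccc4)[C@@H](c1ccc(OCc4ccccc4)c(OCc4ccccc4)c1)O3)[C@@H](OCc4ccccc4)[C@@H](c1ccc(OCc4ccccc4)c(OCc4ccccc4)c1)O2 | intermediate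
19 | protected trimer with free 3-OH in the top unit (fourteen benzyl ethers, bromine at C8 of the middle and bottom units) | O(Cc4ccccc4)c1cc(OCc4ccccc4)c2c(c1)O[C@H](c1ccc(OCc4ccccc4)c(OCc4ccccc4)c1)[C@H](O)[C@H]2c1c(OCc4ccccc4)c(Br)c2c(c1OCc4ccccc4)[C@H](c1c(OCc4ccccc4)c(Br)c3c(c1OCc4ccccc4)C[C@@H](OCc4ccccc4)[C@@H](c1ccc(OCc4ccccc4)c(OCc4ccccc4)c1)O3)[C@@H](OCc4ccccc4)[C@@H](c1ccc(OCc4ccccc4)c(OCc4ccccc4)c1)O2 | intermediate
20 | epicatechin-(4β→6)-epicatechin-(4β→6)-epicatechin | Oc1cc(O)c2c(c1)O[C@H](c1ccc(O)c(O)c1)[C@H](O)[C@H]2c1c(O)cc2c(c1O)[C@H](c1c(O)cc3c(c1O)C[C@@H](O)[C@@H](c1ccc(O)c(O)c1)O3)[C@@H](O)[C@@H](c1ccc(O)c(O)c1)O2 | target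

**Step count**

Total steps: 12. Longest linear sequence: 10 steps (steps 1, 2, 3, 4, 5, 6, 8, 10, 11, 12, from (−)-epicatechin).

**Steps most likely to fail**

Step 10. The cycloaddition may stall because the C3–C4 bond joins a boron-bearing carbon to a methide carbon flanked by two di-ortho-substituted rings. The exo or face preference may be weak, and boron may be lost after C–C bond formation to give an alkenylated diarylmethane. In that case the top unit would be attached as a preformed flavan by known chemistry. Compound 6, whose only free phloroglucinol position is C6 of its upper unit, is coupled with the C4 electrophile 4 under TMSOTf in CH2Cl2 at −78 °C (the reaction type of step 4), attack again occurring anti to the 3-OH. This should give the protected tribromo trimer F1, which is hydrogenolysed under the conditions of step 12. The fallback sets out from 6 (with 4) and rejoins the route at 20.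

Step 11. Formation of the hydroxyborate may trigger β-elimination of the ring C aryloxy group (ring opening between C2 and O1) in the conformer that places C3–B antiperiplanar to C2–O1, in competition with the C-to-O migration. In that case the boron ligand would be exchanged before oxidation. Compound 17 is treated with pinacol and NaHCO3 in MeOH to give the pinacol boronate F2. F2 is oxidised with trimethylamine N-oxide in THF at 60 °C, a neutral oxidant whose adduct rearranges without a free hydroxyborate, and aqueous work-up should return the alcohol. The fallback sets out from 17 and rejoins the route at 19.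

Step 8. The hindered aryl-magnesium species may be protonated by residual phenol, or may fail to add to the electron-rich, chelated aldehyde. In that case the polarity of the benzhydrol disconnection would be reversed. The aryl-magnesium chloride 10 is generated from 7 as in step 8 and quenched with DMF, a small and reactive electrophile, to give the dimer C6-carbaldehyde F3. Phenol 8 is converted with EtMgBr into its bromomagnesium phenoxide F4, which attacks F3 through its ortho carbon in CH2Cl2/toluene (ortho-specific hydroxyalkylation of a magnesium phenoxide through a six-membered chelate). The fallback sets out from 7 and 8 and rejoins the route at 12.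

**Further compounds**

F1 | step 10 | protected tribromo trimer, [8-bromo-tetra-O-benzyl-epicatechin]-(4β→6)-[deca-O-benzyl dibromo dimer], 3-OH of the top unit free | O(Cc4ccccc4)c1cc(OCc4ccccc4)c2c(c1Br)O[C@H](c1ccc(OCc4ccccc4)c(OCc4ccccc4)c1)[C@H](O)[C@H]2c1c(OCc4ccccc4)c(Br)c2c(c1OCc4ccccc4)[C@H](c1c(OCc4ccccc4)c(Br)c3c(c1OCc4ccccc4)C[C@@H](OCc4ccccc4)[C@@H](c1ccc(OCc4ccccc4)c(OCc4ccccc4)c1)O3)[C@@H](OCc4ccccc4)[C@@H](c1ccc(OCc4ccccc4)c(OCc4ccccc4)c1)O2
F2 | step 11 | pinacol boronate at C3 of the top unit of the protected trimer | O(Cc4ccccc4)c1cc(OCc4ccccc4)c2c(c1)O[C@H](c1ccc(OCc4ccccc4)c(OCc4ccccc4)c1)[C@H](B5OC(C)(C)C(C)(C)O5)[C@H]2c1c(OCc4ccccc4)c(Br)c2c(c1OCc4ccccc4)[C@H](c1c(OCc4ccccc4)c(Br)c3c(c1OCc4ccccc4)C[C@@H](OCc4ccccc4)[C@@H](c1ccc(OCc4ccccc4)c(OCc4ccccc4)c1)O3)[C@@H](OCc4ccccc4)[C@@H](c1ccc(OCc4ccccc4)c(OCc4ccccc4)c1)O2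
F3 | step 8 | dimer C6-carbaldehyde (formyl group at C6 of the upper unit of 6) | O=Cc1c(OCc4ccccc4)c(Br)c2c(c1OCc4ccccc4)[C@H](c1c(OCc4ccccc4)c(Br)c3c(c1OCc4ccccc4)C[C@@H](OCc4ccccc4)[C@@H](c1ccc(OCc4ccccc4)c(OCc4ccccc4)c1)O3)[C@@H](OCc4ccccc4)[C@@H](c1ccc(OCc4ccccc4)c(OCc4ccccc4)c1)O2
F4 | step 8 | bromomagnesium 3,5-bis(benzyloxy)phenoxide | Br[Mg]Oc1cc(OCc2ccccc2)cc(OCc2ccccc2)c1
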